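**Retrosynthetic overview**
1. Target ⇒ its triacetate, by hydrolysis of three acetyl groups.
2. Triacetate ⇒ tribromo-4-methyl-ortho-quinone: the benzylic C–O bond is made by a proposed side-chain Thiele–Winter acetoxylation that runs through a para-quinone methide (key step).
3. ortho-Quinone ⇒ tribromo-4-methylcatechol (oxidation) ⇒ 4-methylcatechol: the three C–Br bonds come from exhaustive electrophilic bromination.
4. No ring is formed: the benzene ring and the side-chain carbon are bought together in 4-methylcatechol.

Assumption: the target has no stereocentre (it is achiral), so "single enantiomer" needs no stereocontrol and the SMILES carry no stereodescriptors.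

Step 1
Reactants: 1 4-methylcatechol (4-methylbenzene-1,2-diol)
Product: 2 tribromo-4-methylcatechol (3,4,6-tribromo-5-methylbenzene-1,2-diol)
Conditions: Br2 (3.05 equiv), AcOH, 10 °C to rt, 12 h
Reagents that add atoms: bromine, BrBr
Why: Electrophilic aromatic bromination; each of the three free ring positions is ortho or para to a hydroxyl, so three equivalents of Br2 fill all of them, regiochemistry cannot go wrong, and the methyl group is untouched at this stoichiometry and temperature.

Step 2
Reactants: 2 tribromo-4-methylcatechol (3,4,6-tribromo-5-methylbenzene-1,2-diol)
Product: 3 tribromo-4-methyl-ortho-quinone (3,4,6-tribromo-5-methylcyclohexa-3,5-diene-1,2-dione)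
Conditions: NaIO4 (1.05 equiv), CH2Cl2/H2O (1:1), 0 °C, 20 min; organic layer dried and used crude
Reagents that add atoms: none
Why: Two-electron periodate oxidation of a catechol to its ortho-quinone through a cyclic aryl periodate ester; the fully substituted halogenated quinone has no free ring position for addition or dimerisation and partitions into CH2Cl2 away from the oxidant.

Step 3
Reactants: 3 tribromo-4-methyl-ortho-quinone (3,4,6-tribromo-5-methylcyclohexa-3,5-diene-1,2-dione)
Product: 6 triacetate (2,3,6-tribromo-4,5-diacetoxybenzyl acetate), via para-quinone methide 4 (not isolated), via catechol benzyl acetate 5 (not isolated)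
Conditions: Ac2O/AcOH (4:1), H2SO4 (5 mol%), rt to 45 °C, N2
Reagents that add atoms: acetic acid, CC(=O)O; acetic anhydride, CC(=O)OC(C)=O
Why: Proposed new method: a side-chain Thiele–Winter acetoxylation of an ortho-quinone, in which acid-catalysed vinylogous enolisation of the ring methyl of 3 (conjugated with the carbonyl at the former meta oxygen) gives para-quinone methide 4, O-protonation of 4 unmasks a para-hydroxybenzyl cation that takes up acetic acid at the exocyclic carbon in a rearomatising 1,6-addition to give 5, and acid-catalysed O-acetylation by the solvent Ac2O turns 5 into redox-inert 6 before it can exchange with unreacted 3 (an exchange that is uphill anyway because CH2OAc is more electron-withdrawing than CH3); ring acetoxylation cannot compete because every ring carbon carries bromine, the closest known reaction types are the Thiele–Winter acetoxylation of quinones and the tautomerisation of 4-alkyl-ortho-quinones to para-quinone methides followed by 1,6-addition of an oxygen nucleophile, and no stereocentre is created.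

Step 4
Reactants: 6 triacetate (2,3,6-tribromo-4,5-diacetoxybenzyl acetate)
Product: 7 (2,3,6-tribromo-4,5-dihydroxyphenyl)methanol
Conditions: 2 M aq H2SO4/1,4-dioxane (1:1), 80 °C, Ar, 0.02 M
Reagents that add atoms: none
Why: Acid-catalysed ester hydrolysis (acyl–oxygen cleavage) of the two aryl acetates and the benzylic acetate; water is the only nucleophile present, so any para-hydroxybenzyl cation formed is returned to the same benzyl alcohol and not to an ether, the acidic medium keeps the catechol from autoxidising, and the aryl bromides are inert.

**Compound list**
1 | 4-methylcatechol (4-methylbenzene-1,2-diol) | Cc1ccc(O)c(O)c1 | starting material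
2 | 3,4,6-tribromo-5-methylbenzene-1,2-diol | Cc1c(Br)c(O)c(O)c(Br)c1Br | intermediate
3 | 3,4,6-tribromo-5-methylcyclohexa-3,5-diene-1,2-dione | CC1=C(Br)C(=O)C(=O)C(Br)=C1Br | intermediate
4 | 2,3,5-tribromo-6-hydroxy-4-methylidenecyclohexa-2,5-dien-1-one | C=C1C(Br)=C(O)C(=O)C(Br)=C1Br | intermediate
5 | 2,3,6-tribromo-4,5-dihydroxybenzyl acetate | CC(=O)OCc1c(Br)c(O)c(O)c(Br)c1Br | intermediate
6 | 2,3,6-tribromo-4,5-diacetoxybenzyl acetate | CC(=O)OCc1c(Br)c(OC(C)=O)c(OC(C)=O)c(Br)c1Br | intermediate
7 | (2,3,6-tribromo-4,5-dihydroxyphenyl)methanol | OCc1c(Br)c(O)c(O)c(Br)c1Br | target

Total step count: 4. Longest linear sequence: 4 steps (1 → 2 → 3 → 6 → 7).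

**Three steps most likely to fail**

The first is the proposed new acetoxylation (step 3). The enolisation may be slow, or catechol 5 may exchange redox state with 3 before it is acetylated, giving aldehyde-level products. The fallback uses known chemistry only, sets out from 2 and comes back to the route at 6. Acetylation of 2 (Ac2O, pyridine, rt) gives 3,4,6-tribromo-5-methyl-1,2-phenylene diacetate F1. Wohl–Ziegler radical bromination of the methyl group (NBS 1.1 equiv, AIBN cat., PhCF3, 85 °C) gives 3,4,6-tribromo-5-(bromomethyl)-1,2-phenylene diacetate F2. SN2 displacement of the benzylic bromide with KOAc in DMF at 50 °C gives 6, which goes on to the hydrolysis. This path also avoids the quinone altogether.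

The second is the quinone-forming oxidation (step 2). Quinone 3 may tautomerise or hydrate during isolation. The fallback sets out from 2 and comes back at 7, and never isolates a quinone. Heating 2 with Br2 (1.05 equiv) in 1,2-dichloroethane at 80 °C should brominate the side chain, as ring-brominated para-cresols classically do, through in-situ oxidation, quinone methide formation and HBr addition. This gives 3,4,6-tribromo-5-(bromomethyl)benzene-1,2-diol F3. Solvolysis of this para-hydroxybenzyl bromide in acetone/H2O (1:1) at rt gives 7 directly.

The third is the final deacetylation (step 4). Hydrolysis may be incomplete at the hindered esters, or the product may self-condense to the dibenzyl ether through the para-hydroxybenzyl cation. The fallback sets out from 6 and comes back at 7. It replaces solvolysis by hydride cleavage: i-Bu2AlH (7 equiv), CH2Cl2, −78 °C, then cold 1 M HCl. The three acetyl groups leave as ethanol, no cation or quinone methide can form, and the aryl bromides are inert at this temperature. It makes no compound outside the list (none F0).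

**Further compounds**
F1 | step 3 | 3,4,6-tribromo-5-methyl-1,2-phenylene diacetate | Cc1c(Br)c(OC(C)=O)c(OC(C)=O)c(Br)c1Br
F2 | step 3 | 3,4,6-tribromo-5-(bromomethyl)-1,2-phenylene diacetate | BrCc1c(Br)c(OC(C)=O)c(OC(C)=O)c(Br)c1Br
F3 | step 2 | 3,4,6-tribromo-5-(bromomethyl)benzene-1,2-diol | BrCc1c(Br)c(O)c(O)c(Br)c1Br
F0 | step 4 | none | none
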